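The green run needs 90.0 min to reach 20.0% of product, while the teal run, with 4.00 times the catalyst, passes that mark after about 17.5 min by interpolation.

| setting | green | teal | flask |
|---|---|---|---|
| substrate | 0.20 M | 0.20 M | 0.20 M |
| partner | 1.5 equiv | 1.5 equiv | 1.50 equiv |
| protic impurity | 0.040 M | 0.040 M | 0.0400 M |
| free catalyst | 1 mol% | 4 mol% | 2 mol% |
| remark | run made earlier | run made earlier |  |

- green (time / min: product / %, substrate / %): 6.00: 1.1, 99.0; 20.0: 4.4, 93.8; 30.0: 7.7, 91.7; 50.0: 13.8, 87.2; 80.0: 17.2, 81.7; 90.0: 20.0, 80.9
- teal (time / min: product / %, substrate / %): 8.00: 10.3, 88.5; 12.0: 13.5, 84.8; 20.0: 23.0, 78.3; 40.0: 39.8, 60.3; 60.0: 48.9, 48.9; 90.0: 59.9, 41.0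

(readings scatter by 1 percentage point)

- apparent order in free catalyst when 30% of the substrate are converted (percent change of the rate of making product for one percent more free catalyst charged)
- apparent order in partner when 30% of the substrate are converted (percent change of the rate of making product for one percent more partner charged)

- no earlier run changes the charge of partner; that part of a forecast is a guess

I read the catalyst order near that mark in two ways. Rates first: taking product gained and substrate lost together, over 12.0 min to 20.0 min in teal and 50.0 min to 90.0 min in green, teal reads 6.40 times faster, an order of 1.34. Times next: their ratio is 5.15, more than 4.00, an order of 1.18.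

The two part, and I take the time ratio to be the one that cheats, since it averages over each whole run while green arrives at the mark later, in an older flask. So I suppose that the rate per catalyst falls with age at any loading. Substrate is the limiting reagent by the charge, but partner is unseen, so it is my suspect. A mean rate falls at half that speed, which gives the partner clock, the fractional loss of rate per catalyst each minute, 0.00697 min⁻¹. Between the middles of the two intervals it predicts a rate ratio of 5.83, against 6.40 read from the same two runs.

With the same clock held at every loading, more catalyst reaches a given conversion earlier, in a younger flask, so under this supposition the order at that conversion is the exponential of clock times time. Teal reaches 30% at about 28.3 min. The clock then puts the flask, at 2 mol%, there at 63.7 min, with an order of 1.56. Assuming first order in partner, which no earlier run tests, I commit to the same figure for partner.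

The forecast gives 1.15 (0.9 to 1.4) and 0.7 (0 to 1.2), with a catalyst order that could “reflect the excess protic impurity sequestering catalyst”. The flask gives 2.4 for catalyst and 2.2 for partner.

    partner + free catalyst → catalyst intermediate A (k = 2.41 M⁻¹ min⁻¹)
    catalyst intermediate A → released group + catalyst intermediate B (k = 1.30 min⁻¹)
    substrate + catalyst intermediate B → catalyst intermediate C (k = 7.59 M⁻¹ min⁻¹)
    catalyst intermediate C → free catalyst + product (k = 20.4 min⁻¹)
    partner + protic impurity → quenched reagent (k = 0.0527 M⁻¹ min⁻¹)
    partner → decomposed reagent (k = 0.0145 min⁻¹)

The flask reaches 30% conversion at 65.7 min, close to my 63.7 min, but 0.00697 min⁻¹ over that time gives an order of only 1.58. In the flask, loss of partner to decomposed reagent is the largest single effect on both orders. At 1.00 h in the flask, decomposed reagent holds 48.6% of the partner charge, with 26.7% left. Taking that step's 0.0145 min⁻¹ as the clock, the rule gives 2.59. Setting the clock to zero, the rule gives 1. In the simulated run without that step, the orders are 1.0 for catalyst and 0.68 for partner.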